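**Plan** (prostanoid numbering: C1 = lactone carbonyl, ring A = cyclopentanone C8–C12, C15 = lactone carbinol, C20 = chain end)
- Cuts, in retrosynthetic order: the 11-acetate; the C5=C6 bond of the 13-membered lactone (alkyne metathesis, then Z-semihydrogenation) and the C1–O15 ester; the C7–C8 bond (alkylation of a ring A β-ketoester whose extra carboxyl is lost later); the C8–C12 bond of ring A; then C10–C11 (aldol), C12=C13 (Wittig) and C15–C16 (diyne coupling).
- Feature used: C12 of ring A, the C13=C14 E-alkene and the C15 oxygen stand in a 1,4-relationship, and C8 lies next to the C9 ketone. A C12=C13 alkene carrying a C14–C15 epoxide therefore gives, with zerovalent palladium, a π-allyl over C12–C14 onto which an acidic C8 β-ketoester carbon can close.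
- Forward: C13–C20 cis-epoxy alcohol, C11–C20 epoxy enal, C8–C20 β-ketoester, ring A (step 9), butynyl on C8, hept-5-ynoate on O15, 13-membered ring by alkyne metathesis, then 5Z alkene, loss of the auxiliary carboxyl and silyl group, and the 11-acetate.
- Stereochemistry: C15 and the relay centre C14 from Sharpless epoxidation; C11 from a ligand-controlled vinylogous aldol; C12 by 1,4-chirality transfer from C14; C8 by protonation trans to C12 after decarboxylation; 17Z and 5Z by alkyne semihydrogenation; 13E from the syn,syn π-allyl.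

Key step: step 9

Assumption: (S)-Tol-BINAP is taken as the ligand antipode that sends the dienolate to the Re face of enal 8 (giving 11R); should a test run show the opposite sense, (R)-Tol-BINAP is used and nothing else changes.

Step 1
Reactants: 1 (propargyl alcohol); 2 (1-bromopent-2-yne)
Product: 3 octa-2,5-diyn-1-ol
Conditions: CuI, K2CO3, n-Bu4NCl, DMF, rt
Reagents that add atoms: none
Why: Copper acetylide substitution of a primary propargylic bromide (skipped-diyne coupling) should form the C15–C16 bond without allene formation and tolerates the free hydroxyl.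

Step 2
Reactants: 3 (octa-2,5-diyn-1-ol)
Product: 4 (2Z,5Z)-octa-2,5-dien-1-ol
Conditions: H2 (1 atm), Ni(OAc)2·4H2O, NaBH4, ethylenediamine, EtOH, rt
Reagents that add atoms: none
Why: Syn addition of hydrogen on Ni2B moderated by ethylenediamine (alkyne semihydrogenation) should stop at the diene and give both alkenes with Z geometry.

Step 3
Reactants: 4 ((2Z,5Z)-octa-2,5-dien-1-ol)
Product: 5 [(2R,3S)-3-[(2Z)-pent-2-en-1-yl]oxiran-2-yl]methanol
Conditions: Ti(OiPr)4 (20 mol %), D-(−)-diethyl tartrate (24 mol %), t-BuOOH, 4 Å MS, CH2Cl2, −20 °C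
Reagents that add atoms: tert-butyl hydroperoxide, CC(C)(C)OO
Why: In the Sharpless asymmetric epoxidation the Ti(OiPr)4/tartrate complex binds the allylic hydroxyl, so only the allylic alkene reacts, the D-(−)-tartrate sets the 2R,3S oxirane (prostanoid 14R,15S) and the cis relationship follows from the Z alkene, any minor enantiomer ending as a separable diastereomer after step 6.

Step 4
Reactants: 5 (cis-epoxy alcohol); 6 ((triphenylphosphoranylidene)acetaldehyde)
Product: 8 (2E)-3-[(2R,3S)-3-[(2Z)-pent-2-en-1-yl]oxiran-2-yl]prop-2-enal, via epoxy aldehyde 7 (not isolated)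
Conditions: PhI(OAc)2, TEMPO (10 mol %), CH2Cl2, rt; then 6 (1.2 equiv), rt
Reagents that add atoms: none
Why: Oxoammonium (TEMPO) oxidation should give the cis-epoxy aldehyde without base-induced epimerisation, and the stabilised formyl ylide then gives the E enal in a Wittig olefination that is faster on the epoxy aldehyde than on the enal product.

Step 5
Reactants: 9 (2,2,6-trimethyl-4H-1,3-dioxin-4-one)
Product: 10 2,2-dimethyl-6-methylidene-4-(trimethylsilyloxy)-6H-1,3-dioxine
Conditions: LiN(iPr)2 (LDA), THF, −78 °C; Me3SiCl, −78 °C to rt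
Reagents that add atoms: chlorotrimethylsilane, C[Si](C)(C)Cl
Why: Kinetic γ-deprotonation of the dioxinone methyl group followed by O-silylation gives the silyl dienolate, a standard acetoacetate γ-anion equivalent.

Step 6
Reactants: 8 (epoxy enal); 10 (silyl dienolate)
Product: 12 6-[(2R,3E)-2-hydroxy-4-[(2R,3S)-3-[(2Z)-pent-2-en-1-yl]oxiran-2-yl]but-3-en-1-yl]-2,2-dimethyl-4H-1,3-dioxin-4-one, via O-trimethylsilyl aldol adduct 11 (not isolated)
Conditions: Cu(OTf)2 (5 mol %), (S)-Tol-BINAP (5.5 mol %), (Bu4N)(Ph3SiF2) (10 mol %), THF, −78 °C; then aqueous citric acid, MeOH, 0 °C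
Reagents that add atoms: none
Why: A catalytic enantioselective vinylogous Mukaiyama aldol through the chiral copper dienolate formed from Cu(OTf)2, (S)-Tol-BINAP and (Bu4N)(Ph3SiF2) should add the γ-carbon 1,2 to the enal on its Re face, setting the 11R carbinol by ligand control independently of the remote epoxide, and the labile O-silyl group is hydrolysed on work-up.

Step 7
Reactants: 12 (dioxinone alcohol)
Product: 13 6-[(2R,3E)-2-[(tert-butyldimethylsilyl)oxy]-4-[(2R,3S)-3-[(2Z)-pent-2-en-1-yl]oxiran-2-yl]but-3-en-1-yl]-2,2-dimethyl-4H-1,3-dioxin-4-one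
Conditions: TBSCl, imidazole, DMF, rt
Reagents that add atoms: tert-butyldimethylsilyl chloride, CC(C)(C)[Si](C)(C)Cl
Why: Imidazole-promoted silylation of the secondary allylic alcohol is non-acidic toward the vinyl epoxide and is needed before the acylketene is unmasked, because a free δ-hydroxyl would lactonise.

Step 8
Reactants: 13 (silylated dioxinone)
Product: 15 2-(trimethylsilyl)ethyl (5R,6E)-5-[(tert-butyldimethylsilyl)oxy]-3-oxo-7-[(2R,3S)-3-[(2Z)-pent-2-en-1-yl]oxiran-2-yl]hept-6-enoate, via acylketene 14 (not isolated)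
Conditions: Me3SiCH2CH2OH (3 equiv), toluene, 110 °C
Reagents that add atoms: 2-(trimethylsilyl)ethanol, C[Si](C)(C)CCO
Why: Thermal retro-[4+2] fragmentation of the dioxinone releases acetone and an acylketene that the alcohol traps as the β-ketoester (dioxinone thermolysis), neutral conditions that should leave the vinyl epoxide and silyl ether intact.

Step 9
Reactants: 15 (acyclic epoxy β-ketoester)
Product: 16 2-(trimethylsilyl)ethyl (1R,2R,3R)-3-[(tert-butyldimethylsilyl)oxy]-2-[(1E,3S,5Z)-3-hydroxyocta-1,5-dien-1-yl]-5-oxocyclopentane-1-carboxylate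
Conditions: Pd(PPh3)4 (5 mol %), THF (0.02 M), 0 °C to rt
Reagents that add atoms: none
Why: Zerovalent palladium ionises the allylic C14–O bond of the epoxide with inversion, giving a zwitterionic syn,syn π-allyl over C12–C14 whose C15 alkoxide deprotonates the β-ketoester at C8, so the reaction runs without added base. The soft C8 enolate then attacks C12 on the face opposite palladium, which is the intramolecular, neutral Tsuji–Trost alkylation known for 1,3-diene monoepoxides with β-dicarbonyl pronucleophiles (net 1,4-addition). Ring A closes in a 5-exo mode with the allyl unit outside the ring, favoured over the 7-membered closure at C14, and any enol ether formed through oxygen can re-ionise and drain to the C-alkylated ketone. C12 is controlled by the 14R epoxide carbon through double inversion (net syn SN2′ transfer from the 12E, cis-epoxide geometry), C15 keeps its oxygen and S configuration, and the syn,syn allyl gives the 13E alkene. C8 is set under thermodynamic control, the enolisable β-ketoester settling trans to the C12 chain. The step needs C12 over C14 regiocontrol, C- over O-alkylation and clean chirality transfer, which ring size, the stabilised enolate, dilute conditions with low catalyst loading (little palladium–palladium exchange) and the 11R silyloxy group, trans to the incoming C8 in the favoured transition state, should secure.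

Step 10
Reactants: 16 (ring A β-ketoester); 17 (1-bromobut-2-yne)
Product: 18 2-(trimethylsilyl)ethyl (1S,2R,3R)-1-(but-2-yn-1-yl)-3-[(tert-butyldimethylsilyl)oxy]-2-[(1E,3S,5Z)-3-hydroxyocta-1,5-dien-1-yl]-5-oxocyclopentane-1-carboxylate
Conditions: K2CO3, acetone, rt
Reagents that add atoms: none
Why: C-alkylation of the β-ketoester potassium enolate with the propargylic bromide (SN2) should occur on the ring face opposite the adjacent C12 chain, placing the butynyl group (C7 to C5) trans to C12, while the weak base leaves the free C15 hydroxyl and the β-silyloxy ketone alone.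

Step 11
Reactants: 18 (alkylated β-ketoester); 19 (hept-5-ynoic acid)
Product: 20 2-(trimethylsilyl)ethyl (1S,2R,3R)-1-(but-2-yn-1-yl)-3-[(tert-butyldimethylsilyl)oxy]-2-[(1E,3S,5Z)-3-(hept-5-ynoyloxy)octa-1,5-dien-1-yl]-5-oxocyclopentane-1-carboxylate
Conditions: DCC, DMAP (20 mol %), CH2Cl2, 0 °C to rt
Reagents that add atoms: none
Why: Steglich esterification acylates the only free hydroxyl, the secondary allylic C15 alcohol, with retention because its C–O bond is not touched.

Step 12
Reactants: 20 (diyne ester)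
Product: 21 2-(trimethylsilyl)ethyl (8S,11R,12R,15S)-11-[(tert-butyldimethylsilyl)oxy]-9-oxo-5,6-didehydroprosta-13E,17Z-dien-1,15-olide-8-carboxylate (13-membered cycloalkyne lactone)
Conditions: Mo(≡CC6H4-4-OMe)(OSiPh3)3 (5 mol %), 5 Å MS, toluene (2 mM), rt to 60 °C
Reagents that add atoms: none
Why: Ring-closing alkyne metathesis with the alkylidyne Mo(≡CC6H4-4-OMe)(OSiPh3)3, which ignores alkenes, ketone, esters and silyl ether, should join the two methyl-capped alkynes into the 13-membered ring (C5≡C6), driven by uptake of but-2-yne on the sieves under high dilution.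

Step 13
Reactants: 21 (cycloalkyne lactone)
Product: 22 2-(trimethylsilyl)ethyl (8S,11R,12R,15S)-11-[(tert-butyldimethylsilyl)oxy]-9-oxoprosta-5Z,13E,17Z-trien-1,15-olide-8-carboxylate
Conditions: H2 (1 atm), Pd/CaCO3 poisoned with Pb(OAc)2, quinoline, EtOAc, rt
Reagents that add atoms: none
Why: Lindlar semihydrogenation adds hydrogen syn to the ring alkyne only, giving the 5Z alkene and leaving the 13E and 17Z alkenes and the allylic lactone untouched.

Step 14
Reactants: 22 (silyl-protected β-ketoester lactone)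
Product: 25 PGE3 1,15-lactone [(8R,11R,12R,15S)-11-hydroxy-9-oxoprosta-5Z,13E,17Z-trien-1,15-olide], via beta-keto acid 23 (not isolated), via 11-O-TBS ketone 24 (not isolated)
Conditions: (Me2N)3S(Me3SiF2) (TASF, 4 equiv), DMF/H2O (20:1), 0 °C to rt
Reagents that add atoms: none
Why: Fluoride attacks the silicon of the 2-silylethyl ester (fragmentation to ethene and the β-keto carboxylate, which decarboxylates) and cleaves the silyl ether, and protonation at C8 in the wet medium should give the more stable 8,12-trans ketone (fluoride-induced dealkoxycarbonylation and desilylation).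

Step 15
Reactants: 25 (PGE3 1,15-lactone)
Product: 26 PGE3 1,15-lactone 11-acetate [(8R,11R,12R,15S)-11-acetoxy-9-oxoprosta-5Z,13E,17Z-trien-1,15-olide]
Conditions: Ac2O, pyridine, 0 °C to rt
Reagents that add atoms: acetic anhydride, CC(=O)OC(C)=O
Why: Acylation of the single free secondary hydroxyl with acetic anhydride in pyridine is mild enough for the β-hydroxy ketone of a prostaglandin E lactone and completes the target.

**Compound list**
1 | propargyl alcohol (prop-2-yn-1-ol) | C#CCO | starting material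
2 | 1-bromopent-2-yne | CCC#CCBr | starting material
3 | octa-2,5-diyn-1-ol | CCC#CCC#CCO | intermediate
4 | (2Z,5Z)-octa-2,5-dien-1-ol | CC/C=C\C/C=C\CO | intermediate
5 | [(2R,3S)-3-[(2Z)-pent-2-en-1-yl]oxiran-2-yl]methanol | CC/C=C\C[C@@H]1O[C@@H]1CO | intermediate
6 | (triphenylphosphoranylidene)acetaldehyde | O=CC=P(c1ccccc1)(c1ccccc1)c1ccccc1 | starting material
7 | (2S,3S)-3-[(2Z)-pent-2-en-1-yl]oxirane-2-carbaldehyde | CC/C=C\C[C@@H]1O[C@@H]1C=O | intermediate
8 | (2E)-3-[(2R,3S)-3-[(2Z)-pent-2-en-1-yl]oxiran-2-yl]prop-2-enal | CC/C=C\C[C@@H]1O[C@@H]1/C=C/C=O | intermediate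
9 | 2,2,6-trimethyl-4H-1,3-dioxin-4-one | CC1=CC(=O)OC(C)(C)O1 | starting material
10 | 2,2-dimethyl-6-methylidene-4-(trimethylsilyloxy)-6H-1,3-dioxine | C=C1C=C(O[Si](C)(C)C)OC(C)(C)O1 | intermediate
11 | 2,2-dimethyl-6-[(2R,3E)-4-[(2R,3S)-3-[(2Z)-pent-2-en-1-yl]oxiran-2-yl]-2-(trimethylsilyloxy)but-3-en-1-yl]-4H-1,3-dioxin-4-one | CC/C=C\C[C@@H]1O[C@@H]1/C=C/[C@H](O[Si](C)(C)C)CC1=CC(=O)OC(C)(C)O1 | intermediate
12 | 6-[(2R,3E)-2-hydroxy-4-[(2R,3S)-3-[(2Z)-pent-2-en-1-yl]oxiran-2-yl]but-3-en-1-yl]-2,2-dimethyl-4H-1,3-dioxin-4-one | CC/C=C\C[C@@H]1O[C@@H]1/C=C/[C@H](O)CC1=CC(=O)OC(C)(C)O1 | intermediate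
13 | 6-[(2R,3E)-2-[(tert-butyldimethylsilyl)oxy]-4-[(2R,3S)-3-[(2Z)-pent-2-en-1-yl]oxiran-2-yl]but-3-en-1-yl]-2,2-dimethyl-4H-1,3-dioxin-4-one | CC/C=C\C[C@@H]1O[C@@H]1/C=C/[C@H](O[Si](C)(C)C(C)(C)C)CC1=CC(=O)OC(C)(C)O1 | intermediate
14 | (5R,6E)-5-[(tert-butyldimethylsilyl)oxy]-7-[(2R,3S)-3-[(2Z)-pent-2-en-1-yl]oxiran-2-yl]hepta-1,6-diene-1,3-dione (acylketene) | CC/C=C\C[C@@H]1O[C@@H]1/C=C/[C@H](O[Si](C)(C)C(C)(C)C)CC(=O)C=C=O | intermediate
15 | 2-(trimethylsilyl)ethyl (5R,6E)-5-[(tert-butyldimethylsilyl)oxy]-3-oxo-7-[(2R,3S)-3-[(2Z)-pent-2-en-1-yl]oxiran-2-yl]hept-6-enoate | CC/C=C\C[C@@H]1O[C@@H]1/C=C/[C@H](O[Si](C)(C)C(C)(C)C)CC(=O)CC(=O)OCC[Si](C)(C)C | intermediate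
16 | 2-(trimethylsilyl)ethyl (1R,2R,3R)-3-[(tert-butyldimethylsilyl)oxy]-2-[(1E,3S,5Z)-3-hydroxyocta-1,5-dien-1-yl]-5-oxocyclopentane-1-carboxylate | CC/C=C\C[C@H](O)/C=C/[C@H]1[C@H](O[Si](C)(C)C(C)(C)C)CC(=O)[C@@H]1C(=O)OCC[Si](C)(C)C | intermediate
17 | 1-bromobut-2-yne | CC#CCBr | starting material
18 | 2-(trimethylsilyl)ethyl (1S,2R,3R)-1-(but-2-yn-1-yl)-3-[(tert-butyldimethylsilyl)oxy]-2-[(1E,3S,5Z)-3-hydroxyocta-1,5-dien-1-yl]-5-oxocyclopentane-1-carboxylate | CC/C=C\C[C@H](O)/C=C/[C@H]1[C@H](O[Si](C)(C)C(C)(C)C)CC(=O)[C@]1(C(=O)OCC[Si](C)(C)C)CC#CC | intermediate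
19 | hept-5-ynoic acid | CC#CCCCC(=O)O | starting material
20 | 2-(trimethylsilyl)ethyl (1S,2R,3R)-1-(but-2-yn-1-yl)-3-[(tert-butyldimethylsilyl)oxy]-2-[(1E,3S,5Z)-3-(hept-5-ynoyloxy)octa-1,5-dien-1-yl]-5-oxocyclopentane-1-carboxylate | CC/C=C\C[C@H](OC(=O)CCCC#CC)/C=C/[C@H]1[C@H](O[Si](C)(C)C(C)(C)C)CC(=O)[C@]1(C(=O)OCC[Si](C)(C)C)CC#CC | intermediate
21 | 2-(trimethylsilyl)ethyl (8S,11R,12R,15S)-11-[(tert-butyldimethylsilyl)oxy]-9-oxo-5,6-didehydroprosta-13E,17Z-dien-1,15-olide-8-carboxylate | CC/C=C\C[C@H]1/C=C/[C@H]2[C@H](O[Si](C)(C)C(C)(C)C)CC(=O)[C@]2(C(=O)OCC[Si](C)(C)C)CC#CCCCC(=O)O1 | intermediate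
22 | 2-(trimethylsilyl)ethyl (8S,11R,12R,15S)-11-[(tert-butyldimethylsilyl)oxy]-9-oxoprosta-5Z,13E,17Z-trien-1,15-olide-8-carboxylate | CC/C=C\C[C@H]1/C=C/[C@H]2[C@H](O[Si](C)(C)C(C)(C)C)CC(=O)[C@]2(C(=O)OCC[Si](C)(C)C)C/C=C\CCCC(=O)O1 | intermediate
23 | (8S,11R,12R,15S)-11-[(tert-butyldimethylsilyl)oxy]-9-oxoprosta-5Z,13E,17Z-trien-1,15-olide-8-carboxylic acid | CC/C=C\C[C@H]1/C=C/[C@H]2[C@H](O[Si](C)(C)C(C)(C)C)CC(=O)[C@]2(C(=O)O)C/C=C\CCCC(=O)O1 | intermediate
24 | (8R,11R,12R,15S)-11-[(tert-butyldimethylsilyl)oxy]-9-oxoprosta-5Z,13E,17Z-trien-1,15-olide | CC/C=C\C[C@H]1/C=C/[C@H]2[C@H](O[Si](C)(C)C(C)(C)C)CC(=O)[C@@H]2C/C=C\CCCC(=O)O1 | intermediate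
25 | PGE3 1,15-lactone, (8R,11R,12R,15S)-11-hydroxy-9-oxoprosta-5Z,13E,17Z-trien-1,15-olide | CC/C=C\C[C@H]1/C=C/[C@H]2[C@H](O)CC(=O)[C@@H]2C/C=C\CCCC(=O)O1 | intermediate
26 | PGE3 1,15-lactone 11-acetate (CNP0328883.2), (8R,11R,12R,15S)-11-acetoxy-9-oxoprosta-5Z,13E,17Z-trien-1,15-olide | CC/C=C\C[C@H]1/C=C/[C@H]2[C@H](OC(C)=O)CC(=O)[C@@H]2C/C=C\CCCC(=O)O1 | target

**Count**
Total steps: 15. Longest linear sequence: 14 (steps 1–4 and 6–15 from 1 and 2; step 5 prepares 10 from 9).

**Steps most likely to fail**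

Step 9 (ring A closure on the π-allyl). What may go wrong: capture of the π-allyl by the doubly activated C8 methylene may be slow or unselective, so that closure through the enol oxygen, β-hydride loss to a diene, or renewed allylation of the still acidic ring-closed β-ketoester erodes the yield. The fallback sets out from 15 and comes back at 18. Compound 15 is first C-alkylated with 17 (K2CO3, acetone) to the 2-(but-2-yn-1-yl) β-ketoester F1. The same Pd(PPh3)4 treatment then closes ring A through a mono-substituted enolate that cannot be allylated twice and forms the quaternary C8 directly. This should give 18 beside its C8 epimer F2, which is removed by chromatography, and it merges steps 9 and 10.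

Step 6 (vinylogous aldol). What may go wrong: facial discrimination by the copper–bisphosphine dienolate on this γ,δ-epoxy enal may be insufficient or of the unwanted sense, or Lewis-acidic Cu(OTf)2 may open the vinyl epoxide. The fallback sets out from 8 and comes back at 15, using an auxiliary-controlled acetate aldol whose sense is established for simple aldehydes. The doubly lithiated (R)-2-hydroxy-1,2,2-triphenylethyl acetate (LiN(iPr)2, THF, then MgBr2, about −100 °C) adds to 8 to give the (3R)-hydroxy ester of the auxiliary F3. K2CO3 in MeOH transesterifies it to the methyl (3R)-hydroxy ester F4, and TBSCl with imidazole gives the silyl ether F5. A crossed Claisen condensation with the lithium enolate of 2-(trimethylsilyl)ethyl acetate (3 equiv, THF, −78 to −20 °C) then gives 15.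

Step 14 (fluoride unmasking). What may go wrong: under fluoride the C9 ketone can enolise toward C10 and expel the C11 oxygen (E1cB dehydration to the cyclopentenone), or the basic medium may open the lactone. The fallback sets out from 22 and comes back at 26, with an all-acidic endgame and the acetate installed before decarboxylation. Aqueous HF in MeCN removes only the silyl ether to give the 11-hydroxy β-ketoester F6, and Ac2O in pyridine gives the 11-acetate F7. CF3CO2H in CH2Cl2 (0 °C to rt) then cleaves the 2-silylethyl ester by acid-induced fragmentation to the β-keto acid F8, which should lose CO2 on gentle warming to give 26 directly.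

**Further compounds**
F1 | step 9 | 2-(trimethylsilyl)ethyl (5R,6E)-2-(but-2-yn-1-yl)-5-[(tert-butyldimethylsilyl)oxy]-3-oxo-7-[(2R,3S)-3-[(2Z)-pent-2-en-1-yl]oxiran-2-yl]hept-6-enoate (both C2 epimers) | CC/C=C\C[C@@H]1O[C@@H]1/C=C/[C@H](O[Si](C)(C)C(C)(C)C)CC(=O)C(CC#CC)C(=O)OCC[Si](C)(C)C
F2 | step 9 | 2-(trimethylsilyl)ethyl (1R,2R,3R)-1-(but-2-yn-1-yl)-3-[(tert-butyldimethylsilyl)oxy]-2-[(1E,3S,5Z)-3-hydroxyocta-1,5-dien-1-yl]-5-oxocyclopentane-1-carboxylate (C8 epimer of 18) | CC/C=C\C[C@H](O)/C=C/[C@H]1[C@H](O[Si](C)(C)C(C)(C)C)CC(=O)[C@@]1(C(=O)OCC[Si](C)(C)C)CC#CC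
F3 | step 6 | (1R)-2-hydroxy-1,2,2-triphenylethyl (3R,4E)-3-hydroxy-5-[(2R,3S)-3-[(2Z)-pent-2-en-1-yl]oxiran-2-yl]pent-4-enoate | CC/C=C\C[C@@H]1O[C@@H]1/C=C/[C@H](O)CC(=O)O[C@H](c1ccccc1)C(O)(c1ccccc1)c1ccccc1
F4 | step 6 | methyl (3R,4E)-3-hydroxy-5-[(2R,3S)-3-[(2Z)-pent-2-en-1-yl]oxiran-2-yl]pent-4-enoate | CC/C=C\C[C@@H]1O[C@@H]1/C=C/[C@H](O)CC(=O)OC
F5 | step 6 | methyl (3R,4E)-3-[(tert-butyldimethylsilyl)oxy]-5-[(2R,3S)-3-[(2Z)-pent-2-en-1-yl]oxiran-2-yl]pent-4-enoate | CC/C=C\C[C@@H]1O[C@@H]1/C=C/[C@H](O[Si](C)(C)C(C)(C)C)CC(=O)OC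
F6 | step 14 | 2-(trimethylsilyl)ethyl (8S,11R,12R,15S)-11-hydroxy-9-oxoprosta-5Z,13E,17Z-trien-1,15-olide-8-carboxylate | CC/C=C\C[C@H]1/C=C/[C@H]2[C@H](O)CC(=O)[C@]2(C(=O)OCC[Si](C)(C)C)C/C=C\CCCC(=O)O1
F7 | step 14 | 2-(trimethylsilyl)ethyl (8S,11R,12R,15S)-11-acetoxy-9-oxoprosta-5Z,13E,17Z-trien-1,15-olide-8-carboxylate | CC/C=C\C[C@H]1/C=C/[C@H]2[C@H](OC(C)=O)CC(=O)[C@]2(C(=O)OCC[Si](C)(C)C)C/C=C\CCCC(=O)O1
F8 | step 14 | (8S,11R,12R,15S)-11-acetoxy-9-oxoprosta-5Z,13E,17Z-trien-1,15-olide-8-carboxylic acid | CC/C=C\C[C@H]1/C=C/[C@H]2[C@H](OC(C)=O)CC(=O)[C@]2(C(=O)O)C/C=C\CCCC(=O)O1
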